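**Plan**

- Retrosynthesis: the four isopropyl ethers come off last. Ring C of unit 1 is cut at O1–C2 and C4–C4a, back to an acetyl group on C4a and 4-methoxybenzaldehyde. Ring C of unit 2 is cut at O1–C2 and C2–C3, back to a biaryl lactone and a phloroacetophenone enolate.
- The lactone carbonyl is cut to CO and an aryl bromide. Ring A of unit 1 is then cut at C8–C8a, C6–C7 and C4a–C8a into an aryl siloxyalkyne and a 3-alkoxycyclobutenone.
- Forward: ring A of unit 1 is built first by benzannulation, then the lactone, ring C of unit 2, the C4a acetyl group, ring C of unit 1, and finally dealkylation.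
- Enabling feature: C8 of unit 1, the carbon bonded to C2' of ring B of unit 2, lies between the oxygen-bearing C7 and C8a, with the third ring-A oxygen on C5 para to it. This is a 2-aryl-3,5-dioxygenated phenol, the pattern a vinylketene and an aryl ynol ether assemble, with only the ketene-derived C8a oxygen left as free OH.
- Stereochemistry: the target has no stereocentre, so nothing has to be controlled.

Key step: step 5

Remark: the target SMILES defines no configuration for the hindered C8–C2' biaryl axis, so it is treated as unassigned (racemic) throughout.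

**Route**

Step 1
Reactants: 1 4-bromo-3-iodoanisole; 2 ethynyltrimethylsilane
Product: 3 [(2-bromo-5-methoxyphenyl)ethynyl]trimethylsilane
Conditions: PdCl2(PPh3)2 (2 mol %), CuI (4 mol %), Et3N, THF, rt
Reagents that add atoms: none
Why: Sonogashira coupling; zerovalent palladium inserts into C–I far faster than into C–Br at room temperature, so only the iodide (the future C2' of ring B of unit 2) should be alkynylated.

Step 2
Reactants: 3 [(2-bromo-5-methoxyphenyl)ethynyl]trimethylsilane
Product: 4 1-bromo-2-ethynyl-4-methoxybenzene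
Conditions: K2CO3 (cat.), MeOH, rt
Reagents that add atoms: none
Why: Base-catalysed methanolysis of the alkynyl C–Si bond (protodesilylation) is fast and should leave the aryl bromide untouched.

Step 3
Reactants: 4 1-bromo-2-ethynyl-4-methoxybenzene
Product: 7 {[(2-bromo-5-methoxyphenyl)ethynyl]oxy}tri(propan-2-yl)silane, via lithium acetylide 5 (not isolated), via lithium ynolate 6 (not isolated)
Conditions: LiN(SiMe3)2, THF, −78 °C; t-BuOOLi (from t-BuOOH and LiN(SiMe3)2), −78 → 0 °C; i-Pr3SiOTf, −78 → 0 °C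
Reagents that add atoms: tert-butyl hydroperoxide, CC(C)(C)OO; tri(propan-2-yl)silyl trifluoromethanesulfonate, CC(C)[Si](OS(=O)(=O)C(F)(F)F)(C(C)C)C(C)C
Why: Oxidation of a lithium acetylide by lithium tert-butyl peroxide to the ynolate followed by O-silylation (the Julia-type ynolate route to siloxyalkynes); the amide base avoids bromine–lithium exchange, and a triisopropylsilyl ynol ether, unlike a benzyl or alkyl one, has no sigmatropic or retro-ene pathway for losing its O-substituent on heating.

Step 4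
Reactants: 8 3-ethoxycyclobut-2-en-1-one
Product: 9 3-(propan-2-yloxy)cyclobut-2-en-1-one
Conditions: i-PrOH (solvent), PPTS (cat.), 35 °C, EtOH removed under reduced pressure
Reagents that add atoms: propan-2-ol, CC(C)O
Why: Acid-catalysed addition–elimination at the β-carbon of a vinylogous ester (transetherification, as with squarate esters), driven by the excess of propan-2-ol and kept below the temperature at which the four-membered ring opens.

Step 5
Reactants: 7 {[(2-bromo-5-methoxyphenyl)ethynyl]oxy}tri(propan-2-yl)silane; 9 3-(propan-2-yloxy)cyclobut-2-en-1-one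
Product: 14 2-(2-bromo-5-methoxyphenyl)-5-(propan-2-yloxy)-3-{[tri(propan-2-yl)silyl]oxy}phenol, via vinylketene 10 (not isolated), via 4-vinylcyclobutenone 11 (not isolated), via dienylketene 12 (not isolated), via cyclohexadienone 13 (not isolated)
Conditions: 9 (1.5 equiv), toluene, 80 → 110 °C, sealed vessel
Reagents that add atoms: none
Why: On heating, 9 should open by 4π electrocyclic ring opening to the alkoxy vinylketene 10, whose C=C=O unit adds to the siloxyalkyne in a [2+2] cycloaddition to give 11; a second 4π opening gives dienylketene 12, and 6π electrocyclisation followed by enolisation of 13 delivers phenol 14. This is the Danheiser benzannulation of a cyclobutenone with a trialkylsiloxyalkyne, the 3-alkoxy group on the cyclobutenone being the only departure from the usual 3-alkyl or 3-aryl cases. Ring A of unit 1 is the one ring formed: the [2+2] step makes C8–C8a and C6–C7, and the thermally allowed disrotatory 6π closure makes C4a–C8a. No stereocentre results, since the one in 11 is destroyed when that ring opens. The selectivity required is the regiochemistry of the [2+2] step: the electrophilic ketene carbonyl carbon must bond to the aryl-bearing alkyne carbon, and the oxygen lone pair of the ynol ether secures this by making that carbon the nucleophilic terminus. The aryl group therefore ends up between the new hydroxyl and the silyloxy group with the isopropoxy group para to it; the free OH and the silyloxy oxygen flank C8 equivalently, so only the C5 oxygen needs to stay distinct in what follows.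

Step 6
Reactants: 14 2-(2-bromo-5-methoxyphenyl)-5-(propan-2-yloxy)-3-{[tri(propan-2-yl)silyl]oxy}phenol
Product: 15 9-methoxy-3-(propan-2-yloxy)-1-{[tri(propan-2-yl)silyl]oxy}-6H-benzo[c]chromen-6-one
Conditions: Pd(OAc)2 (5 mol %), Xantphos (10 mol %), CO (1 atm), Et3N, toluene, 100 °C
Reagents that add atoms: carbon monoxide, [C-]#[O+]
Why: Palladium-catalysed carbonylative lactonisation (intramolecular alkoxycarbonylation): oxidative addition into the aryl bromide, CO insertion and capture of the acylpalladium by the neighbouring phenol should close the six-membered lactone faster than direct C–O coupling to a dibenzofuran.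

Step 7
Reactants: 15 9-methoxy-3-(propan-2-yloxy)-1-{[tri(propan-2-yl)silyl]oxy}-6H-benzo[c]chromen-6-one
Product: 17 9-methoxy-1,3-di(propan-2-yloxy)-6H-benzo[c]chromen-6-one, via caesium phenoxide 16 (not isolated)
Conditions: CsF, 2-bromopropane, DMF, 60 °C
Reagents that add atoms: 2-bromopropane, CC(C)Br
Why: Fluoride cleaves the aryl silyl ether to the caesium phenoxide, which is alkylated in the same pot (desilylative Williamson etherification); anhydrous fluoride cannot open the lactone irreversibly.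

Step 8
Reactants: 18 1-(2,4,6-trihydroxyphenyl)ethan-1-one (2',4',6'-trihydroxyacetophenone)
Product: 19 1-[2-hydroxy-4,6-di(propan-2-yloxy)phenyl]ethan-1-one
Conditions: 2-bromopropane (2.2 equiv), K2CO3, DMF, 60 °C
Reagents that add atoms: 2-bromopropane, CC(C)Br
Why: Williamson etherification; the hydroxyl hydrogen-bonded to the acetyl carbonyl is the least nucleophilic, so alkylation should stop at the 4',6'-diether, as in the standard preparations of 2'-hydroxy-4',6'-dialkoxyacetophenones.

Step 9
Reactants: 17 9-methoxy-1,3-di(propan-2-yloxy)-6H-benzo[c]chromen-6-one; 19 1-[2-hydroxy-4,6-di(propan-2-yloxy)phenyl]ethan-1-one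
Product: 21 1-[2-hydroxy-4,6-di(propan-2-yloxy)phenyl]-3-{2-[2-hydroxy-4,6-di(propan-2-yloxy)phenyl]-4-methoxyphenyl}propane-1,3-dione, via dilithium dianion 20 (not isolated)
Conditions: 19 (2 equiv), LiN(SiMe3)2 (5 equiv), THF, −78 °C; then 17, −78 °C → rt; 1 M HCl
Reagents that add atoms: none
Why: Crossed Claisen condensation: the lithium dianion of the o-hydroxyacetophenone attacks the bay-strained aryl lactone, the ring-A phenoxide is expelled, and the excess base holds the β-diketone as its enolate so that retro-Claisen reclosure is suppressed.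

Step 10
Reactants: 21 1-[2-hydroxy-4,6-di(propan-2-yloxy)phenyl]-3-{2-[2-hydroxy-4,6-di(propan-2-yloxy)phenyl]-4-methoxyphenyl}propane-1,3-dione
Product: 22 2-{2-[2-hydroxy-4,6-di(propan-2-yloxy)phenyl]-4-methoxyphenyl}-5,7-di(propan-2-yloxy)-4H-chromen-4-one
Conditions: H2SO4 (cat.), AcOH, 95 °C
Reagents that add atoms: none
Why: Acid-catalysed cyclodehydration of an o-hydroxyaryl β-diketone to the flavone (the closing step of the Baker–Venkataraman sequence); closure through the ring-A phenol onto the same carbonyl would only rebuild the strained benzo[c]chromene and is reversible, whereas γ-pyrone formation is not.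

Step 11
Reactants: 22 2-{2-[2-hydroxy-4,6-di(propan-2-yloxy)phenyl]-4-methoxyphenyl}-5,7-di(propan-2-yloxy)-4H-chromen-4-one
Product: 24 2-{2-[3-acetyl-2-hydroxy-4,6-di(propan-2-yloxy)phenyl]-4-methoxyphenyl}-5,7-di(propan-2-yloxy)-4H-chromen-4-one, via difluoroboron chelate 23 (not isolated)
Conditions: Ac2O, BF3·OEt2, AcOH, rt → 50 °C; then NaOAc, MeOH/H2O, 60 °C
Reagents that add atoms: acetic anhydride, CC(=O)OC(C)=O
Why: Boron trifluoride-mediated Friedel–Crafts acetylation/Fries rearrangement of an electron-rich phenol; C4a is the only free position ortho to the hydroxyl and the product is trapped as the six-membered difluoroboron chelate, while C6 is shielded by two isopropoxy groups and isopropyl aryl ethers should withstand BF3 at this temperature.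

Step 12
Reactants: 24 2-{2-[3-acetyl-2-hydroxy-4,6-di(propan-2-yloxy)phenyl]-4-methoxyphenyl}-5,7-di(propan-2-yloxy)-4H-chromen-4-one; 25 4-methoxybenzaldehyde
Product: 26 2-{2-[2-hydroxy-3-[(2E)-3-(4-methoxyphenyl)prop-2-enoyl]-4,6-di(propan-2-yloxy)phenyl]-4-methoxyphenyl}-5,7-di(propan-2-yloxy)-4H-chromen-4-one
Conditions: KOH, EtOH, rt
Reagents that add atoms: none
Why: Claisen–Schmidt condensation of the methyl ketone with a non-enolisable aldehyde gives the E-chalcone by E1cB dehydration; the flavone of unit 2 should tolerate ethanolic hydroxide at room temperature.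

Step 13
Reactants: 26 2-{2-[2-hydroxy-3-[(2E)-3-(4-methoxyphenyl)prop-2-enoyl]-4,6-di(propan-2-yloxy)phenyl]-4-methoxyphenyl}-5,7-di(propan-2-yloxy)-4H-chromen-4-one
Product: 27 8-{5-methoxy-2-[4-oxo-5,7-di(propan-2-yloxy)-4H-chromen-2-yl]phenyl}-2-(4-methoxyphenyl)-5,7-di(propan-2-yloxy)-4H-chromen-4-one
Conditions: I2 (10 mol %), DMSO, 130 °C
Reagents that add atoms: none
Why: Iodine/DMSO oxidative cyclisation of a 2'-hydroxychalcone (oxa-Michael closure to the flavanone, α-iodination and loss of HI, with DMSO regenerating iodine); only the C8a hydroxyl is free, so ring C of unit 1 can close in one direction only.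

Step 14
Reactants: 27 8-{5-methoxy-2-[4-oxo-5,7-di(propan-2-yloxy)-4H-chromen-2-yl]phenyl}-2-(4-methoxyphenyl)-5,7-di(propan-2-yloxy)-4H-chromen-4-one
Product: 28 8-[2-(5,7-dihydroxy-4-oxo-4H-chromen-2-yl)-5-methoxyphenyl]-5,7-dihydroxy-2-(4-methoxyphenyl)-4H-chromen-4-one (CNP0394081.0)
Conditions: BCl3, CH2Cl2, −78 °C → rt; then aq. HCl
Reagents that add atoms: none
Why: Boron trichloride dealkylation; secondary isopropyl aryl ethers are cleaved far faster than methyl aryl ethers, so all four isopropyl groups should be removed while the two 4'-methoxy groups, which have no chelating carbonyl neighbour, remain.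

**Compound list**

1 | 4-bromo-3-iodoanisole | COc1ccc(Br)c(I)c1 | starting material
2 | ethynyltrimethylsilane | C#C[Si](C)(C)C | starting material
3 | [(2-bromo-5-methoxyphenyl)ethynyl]trimethylsilane | COc1ccc(Br)c(C#C[Si](C)(C)C)c1 | intermediate
4 | 1-bromo-2-ethynyl-4-methoxybenzene | COc1ccc(Br)c(C#C)c1 | intermediate
5 | lithium (2-bromo-5-methoxyphenyl)acetylide (not isolated) | [Li+].[C-]#Cc1cc(OC)ccc1Br | intermediate
6 | lithium 2-(2-bromo-5-methoxyphenyl)ethynolate (not isolated) | [Li+].[O-]C#Cc1cc(OC)ccc1Br | intermediate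
7 | {[(2-bromo-5-methoxyphenyl)ethynyl]oxy}tri(propan-2-yl)silane | COc1ccc(Br)c(C#CO[Si](C(C)C)(C(C)C)C(C)C)c1 | intermediate
8 | 3-ethoxycyclobut-2-en-1-one | CCOC1=CC(=O)C1 | starting material
9 | 3-(propan-2-yloxy)cyclobut-2-en-1-one | CC(C)OC1=CC(=O)C1 | intermediate
10 | 3-(propan-2-yloxy)buta-1,3-dien-1-one, the vinylketene (not isolated) | C=C(OC(C)C)C=C=O | intermediate
11 | 2-(2-bromo-5-methoxyphenyl)-4-[1-(propan-2-yloxy)ethenyl]-3-{[tri(propan-2-yl)silyl]oxy}cyclobut-2-en-1-one, racemic (not isolated) | O=C1C(c2cc(OC)ccc2Br)=C(O[Si](C(C)C)(C(C)C)C(C)C)C1C(=C)OC(C)C | intermediate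
12 | (3E)-2-(2-bromo-5-methoxyphenyl)-5-(propan-2-yloxy)-3-{[tri(propan-2-yl)silyl]oxy}hexa-1,3,5-trien-1-one, the dienylketene (not isolated) | O=C=C(c1cc(OC)ccc1Br)\C(O[Si](C(C)C)(C(C)C)C(C)C)=C/C(=C)OC(C)C | intermediate
13 | 2-(2-bromo-5-methoxyphenyl)-5-(propan-2-yloxy)-3-{[tri(propan-2-yl)silyl]oxy}cyclohexa-2,4-dien-1-one (not isolated) | O=C1CC(OC(C)C)=CC(O[Si](C(C)C)(C(C)C)C(C)C)=C1c1cc(OC)ccc1Br | intermediate
14 | 2-(2-bromo-5-methoxyphenyl)-5-(propan-2-yloxy)-3-{[tri(propan-2-yl)silyl]oxy}phenol | COc1ccc(Br)c(c1)-c1c(O)cc(OC(C)C)cc1O[Si](C(C)C)(C(C)C)C(C)C | intermediate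
15 | 9-methoxy-3-(propan-2-yloxy)-1-{[tri(propan-2-yl)silyl]oxy}-6H-benzo[c]chromen-6-one | CC(C)[Si](Oc1cc(OC(C)C)cc2OC(=O)c3ccc(OC)cc3-c12)(C(C)C)C(C)C | intermediate
16 | caesium 9-methoxy-6-oxo-3-(propan-2-yloxy)-6H-benzo[c]chromen-1-olate (not isolated) | [Cs+].[O-]c1cc(OC(C)C)cc2OC(=O)c3ccc(OC)cc3-c12 | intermediate
17 | 9-methoxy-1,3-di(propan-2-yloxy)-6H-benzo[c]chromen-6-one | COc1ccc2C(=O)Oc3cc(OC(C)C)cc(OC(C)C)c3-c2c1 | intermediate
18 | 1-(2,4,6-trihydroxyphenyl)ethan-1-one | CC(=O)c1c(O)cc(O)cc1O | starting material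
19 | 1-[2-hydroxy-4,6-di(propan-2-yloxy)phenyl]ethan-1-one | CC(=O)c1c(O)cc(OC(C)C)cc1OC(C)C | intermediate
20 | dilithium 2-(1-oxidoethenyl)-3,5-di(propan-2-yloxy)phenolate (not isolated) | [Li+].[Li+].[O-]C(=C)c1c([O-])cc(OC(C)C)cc1OC(C)C | intermediate
21 | 1-[2-hydroxy-4,6-di(propan-2-yloxy)phenyl]-3-{2-[2-hydroxy-4,6-di(propan-2-yloxy)phenyl]-4-methoxyphenyl}propane-1,3-dione | COc1ccc(C(=O)CC(=O)c2c(O)cc(OC(C)C)cc2OC(C)C)c(c1)-c1c(O)cc(OC(C)C)cc1OC(C)C | intermediate
22 | 2-{2-[2-hydroxy-4,6-di(propan-2-yloxy)phenyl]-4-methoxyphenyl}-5,7-di(propan-2-yloxy)-4H-chromen-4-one | COc1ccc(-c2cc(=O)c3c(OC(C)C)cc(OC(C)C)cc3o2)c(c1)-c1c(O)cc(OC(C)C)cc1OC(C)C | intermediate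
23 | difluoroboron chelate of 24, O,O'-bound through the phenolate and acetyl oxygens (not isolated) | CC1=[O+][B-](F)(F)Oc2c1c(OC(C)C)cc(OC(C)C)c2-c1cc(OC)ccc1-c1cc(=O)c2c(OC(C)C)cc(OC(C)C)cc2o1 | intermediate
24 | 2-{2-[3-acetyl-2-hydroxy-4,6-di(propan-2-yloxy)phenyl]-4-methoxyphenyl}-5,7-di(propan-2-yloxy)-4H-chromen-4-one | COc1ccc(-c2cc(=O)c3c(OC(C)C)cc(OC(C)C)cc3o2)c(c1)-c1c(O)c(C(C)=O)c(OC(C)C)cc1OC(C)C | intermediate
25 | 4-methoxybenzaldehyde | COc1ccc(C=O)cc1 | starting material
26 | 2-{2-[2-hydroxy-3-[(2E)-3-(4-methoxyphenyl)prop-2-enoyl]-4,6-di(propan-2-yloxy)phenyl]-4-methoxyphenyl}-5,7-di(propan-2-yloxy)-4H-chromen-4-one | COc1ccc(/C=C/C(=O)c2c(O)c(-c3cc(OC)ccc3-c3cc(=O)c4c(OC(C)C)cc(OC(C)C)cc4o3)c(OC(C)C)cc2OC(C)C)cc1 | intermediate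
27 | 8-{5-methoxy-2-[4-oxo-5,7-di(propan-2-yloxy)-4H-chromen-2-yl]phenyl}-2-(4-methoxyphenyl)-5,7-di(propan-2-yloxy)-4H-chromen-4-one | COc1ccc(-c2cc(=O)c3c(OC(C)C)cc(OC(C)C)c(-c4cc(OC)ccc4-c4cc(=O)c5c(OC(C)C)cc(OC(C)C)cc5o4)c3o2)cc1 | intermediate
28 | 8-[2-(5,7-dihydroxy-4-oxo-4H-chromen-2-yl)-5-methoxyphenyl]-5,7-dihydroxy-2-(4-methoxyphenyl)-4H-chromen-4-one | COc1ccc(-c2cc(=O)c3c(O)cc(O)c(-c4cc(OC)ccc4-c4cc(=O)c5c(O)cc(O)cc5o4)c3o2)cc1 | target

**Step count**

Total: 14 steps. Longest linear sequence: 12 steps (steps 1, 2, 3, 5, 6, 7, 9, 10, 11, 12, 13, 14); steps 4 and 8 are one-step side branches.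

**Steps most likely to fail, with fallbacks**

Step 5 (benzannulation). The donor-substituted cyclobutenone may open too slowly. The vinylketene, once formed, could then be consumed by dimerisation or by acylating the product phenol instead of adding to the hindered aryl siloxyalkyne.

The fallback brings ring A in intact; it sets out from 1 and comes back to the route at 17. Phloroglucinol would be converted with MOMCl/i-Pr2NEt into 1,3,5-tris(methoxymethoxy)benzene F1. Lithiation between two acetal oxygens (n-BuLi, THF, 0 °C) gives 2,4,6-tris(methoxymethoxy)phenyllithium F2, and quenching with B(OMe)3 and water gives [2,4,6-tris(methoxymethoxy)phenyl]boronic acid F3. Suzuki–Miyaura coupling with 1 at the C–I bond (Pd(OAc)2, SPhos, K3PO4, toluene/H2O, 60 °C) should give 2-(2-bromo-5-methoxyphenyl)-1,3,5-tris(methoxymethoxy)benzene F4. HCl in MeOH would release 2-(2-bromo-5-methoxyphenyl)benzene-1,3,5-triol F5. The carbonylation conditions of step 6 would close it to 1,3-dihydroxy-9-methoxy-6H-benzo[c]chromen-6-one F6, and 2-bromopropane/K2CO3 in DMF would give 17. No oxygen differentiation is needed on this path, because the lactone takes one of the two equivalent ortho hydroxyls and the other two receive the same group.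

Step 11 (C4a acetylation). Acylation may go para to the hydroxyl at C6, or the Lewis acid may dealkylate the C5 ether next to the new carbonyl. The latter would allow ring C to close later on the wrong oxygen.

The fallback uses an ortho-specific, non-acidic C–C bond formation; it sets out from 22 and comes back at 24. Magnesium-mediated ortho-formylation (MgCl2, Et3N, paraformaldehyde, MeCN, reflux) should give 2-hydroxy-3-{5-methoxy-2-[4-oxo-5,7-di(propan-2-yloxy)-4H-chromen-2-yl]phenyl}-4,6-di(propan-2-yloxy)benzaldehyde F9. Aldehyde-selective methyl addition with MeTi(Oi-Pr)3 (THF, −40 °C), which spares the flavone carbonyl, would give 2-{2-[2-hydroxy-3-(1-hydroxyethyl)-4,6-di(propan-2-yloxy)phenyl]-4-methoxyphenyl}-5,7-di(propan-2-yloxy)-4H-chromen-4-one F10. Benzylic oxidation with MnO2 in CH2Cl2 would then give 24.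

Step 9 (lactone opening). The acylation may reverse by retro-Claisen reclosure of the lactone, or proton transfer from the product may quench the dianion and leave lactone unconsumed.

The fallback replaces acylation by the chalcone route; it sets out from 17 and comes back at 22. Reduction with i-Bu2AlH (CH2Cl2, −78 °C) would give the lactol 9-methoxy-1,3-di(propan-2-yloxy)-6H-benzo[c]chromen-6-ol F7. Through its open hydroxy-aldehyde form this should condense with 19 (KOH, EtOH, rt) to (2E)-1-[2-hydroxy-4,6-di(propan-2-yloxy)phenyl]-3-{2-[2-hydroxy-4,6-di(propan-2-yloxy)phenyl]-4-methoxyphenyl}prop-2-en-1-one F8. Oxidative cyclisation with I2 (cat.) in DMSO at 130 °C would then give 22.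

**Further compounds**

F1 | step 5 | 1,3,5-tris(methoxymethoxy)benzene | COCOc1cc(OCOC)cc(OCOC)c1
F2 | step 5 | 2,4,6-tris(methoxymethoxy)phenyllithium | [Li]c1c(OCOC)cc(OCOC)cc1OCOC
F3 | step 5 | [2,4,6-tris(methoxymethoxy)phenyl]boronic acid | OB(O)c1c(OCOC)cc(OCOC)cc1OCOC
F4 | step 5 | 2-(2-bromo-5-methoxyphenyl)-1,3,5-tris(methoxymethoxy)benzene | COCOc1cc(OCOC)c(c(OCOC)c1)-c1cc(OC)ccc1Br
F5 | step 5 | 2-(2-bromo-5-methoxyphenyl)benzene-1,3,5-triol | COc1ccc(Br)c(c1)-c1c(O)cc(O)cc1O
F6 | step 5 | 1,3-dihydroxy-9-methoxy-6H-benzo[c]chromen-6-one | COc1ccc2C(=O)Oc3cc(O)cc(O)c3-c2c1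
F7 | step 9 | 9-methoxy-1,3-di(propan-2-yloxy)-6H-benzo[c]chromen-6-ol (racemic) | COc1ccc2C(O)Oc3cc(OC(C)C)cc(OC(C)C)c3-c2c1
F8 | step 9 | (2E)-1-[2-hydroxy-4,6-di(propan-2-yloxy)phenyl]-3-{2-[2-hydroxy-4,6-di(propan-2-yloxy)phenyl]-4-methoxyphenyl}prop-2-en-1-one | COc1ccc(/C=C/C(=O)c2c(O)cc(OC(C)C)cc2OC(C)C)c(c1)-c1c(O)cc(OC(C)C)cc1OC(C)C
F9 | step 11 | 2-hydroxy-3-{5-methoxy-2-[4-oxo-5,7-di(propan-2-yloxy)-4H-chromen-2-yl]phenyl}-4,6-di(propan-2-yloxy)benzaldehyde | COc1ccc(-c2cc(=O)c3c(OC(C)C)cc(OC(C)C)cc3o2)c(c1)-c1c(O)c(C=O)c(OC(C)C)cc1OC(C)C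
F10 | step 11 | 2-{2-[2-hydroxy-3-(1-hydroxyethyl)-4,6-di(propan-2-yloxy)phenyl]-4-methoxyphenyl}-5,7-di(propan-2-yloxy)-4H-chromen-4-one (racemic at the carbinol) | COc1ccc(-c2cc(=O)c3c(OC(C)C)cc(OC(C)C)cc3o2)c(c1)-c1c(O)c(C(C)O)c(OC(C)C)cc1OC(C)C
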